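The three phenols are masked as MOM ethers. Ring C is then cut at O1–C8a and at C4–C4a together, which leaves ring A as 4-geranyl-3,5-bis(methoxymethoxy)benzyne and the O1–C2–C3–C4 chain with ring B as an (S)-3-aryl-3-silyloxypropanoate.
Enabling feature: the oxygen on C5 of ring A stands next to C4a and polarises the C4a≡C8a aryne bond. O1 therefore adds to C8a, and the carbanion arises at C4a, within reach of the ester carbon C4 for a six-membered closure.
The geranyl group is already fixed at C6 between the two ring A oxygens, so the 6- versus 8-geranyl ambiguity of chalcone cyclisations cannot arise.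
Forward: the ring A fragment comes from resorcinol (MOM, ortho-metalation/geranylation, C–H borylation/oxidation, carbamate-directed silylation, triflation). The ring B fragment comes from 3'-hydroxy-4'-methoxyacetophenone (MOM, Claisen condensation, transfer hydrogenation, O-silylation). The two are joined with closure of ring C and then deprotected.
Stereochemistry: C2 is set by Noyori transfer hydrogenation with the (S,S) catalyst, and its C–O bond is never broken afterwards. The E alkene comes in with geranyl bromide.

Key step: step 11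

Remark: flavanone numbering is used (O1, C2, C3, C4, C4a, C5 to C8, C8a). Geranyl means (2E)-3,7-dimethylocta-2,6-dien-1-yl. The target SMILES corresponds to the (2S) enantiomer.

Step 1
Reactants: 1 resorcinol
Product: 2 1,3-bis(methoxymethoxy)benzene
Conditions: MOMCl (2.5 equiv), iPr2NEt (3 equiv), CH2Cl2, 0 °C to rt
Reagents that add atoms: chloromethyl methyl ether, COCCl
Why: Base-mediated O-alkylation of both phenols (acetal protection) is routine and installs the groups that later direct the metalations on ring A.

Step 2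
Reactants: 2 1,3-bis(methoxymethoxy)benzene; 3 geranyl bromide
Product: 5 2-geranyl-1,3-bis(methoxymethoxy)benzene, via aryllithium 4 (not isolated)
Conditions: n-BuLi (1.1 equiv), THF, 0 °C to rt; then 3, −78 °C to rt
Reagents that add atoms: n-butyllithium, [Li]CCCC (its lithium stays only in 4)
Why: Directed ortho-metalation occurs at the carbon flanked by both OMOM groups (cooperative coordination), and SN2 allylation of 4 with the primary allylic bromide keeps the E alkene of 3.

Step 3
Reactants: 5 2-geranyl-1,3-bis(methoxymethoxy)benzene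
Product: 7 4-geranyl-3,5-bis(methoxymethoxy)phenol, via aryl boronate 6 (not isolated)
Conditions: [Ir(OMe)(cod)]2 (1.5 mol %), dtbpy (3 mol %), B2pin2 (1.0 equiv), THF, 60 °C; then 30% H2O2, aq NaOH, 0 °C
Reagents that add atoms: hydrogen peroxide, OO; bis(pinacolato)diboron, CC1(C)OB(OC1(C)C)B1OC(C)(C)C(C)(C)O1 (its boron stays only in 6)
Why: Sterically governed C–H borylation of a 1,2,3-trisubstituted arene reaches only the C–H without an ortho substituent (para to the geranyl group), and basic peroxide oxidises the boronate in the same flask without touching isolated trisubstituted alkenes.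

Step 4
Reactants: 7 4-geranyl-3,5-bis(methoxymethoxy)phenol
Product: 8 4-geranyl-3,5-bis(methoxymethoxy)phenyl N-isopropylcarbamate
Conditions: iPrNCO (1.5 equiv), Et3N (0.2 equiv), CH2Cl2, rt
Reagents that add atoms: isopropyl isocyanate, CC(C)N=C=O
Why: Amine-catalysed addition of a phenol to an isocyanate gives the carbamate, which serves as a strong and easily removed directing group.

Step 5
Reactants: 8 4-geranyl-3,5-bis(methoxymethoxy)phenyl N-isopropylcarbamate
Product: 12 4-geranyl-3,5-bis(methoxymethoxy)-2-(trimethylsilyl)phenyl N-isopropylcarbamate, via N-silyl carbamate 9 (not isolated), via aryllithium 10 (not isolated), via bis-silyl carbamate 11 (not isolated)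
Conditions: TBSOTf (1.05 equiv), TMEDA, Et2O, 0 °C to rt; n-BuLi, TMEDA, −78 °C; TMSCl, −78 °C to rt; aq citric acid
Reagents that add atoms: chlorotrimethylsilane, C[Si](C)(C)Cl; tert-butyldimethylsilyl triflate, CC(C)(C)[Si](C)(C)OS(=O)(=O)C(F)(F)F (its silyl group stays only in 9 to 11); n-butyllithium, [Li]CCCC (its lithium stays only in 10)
Why: N-silylation masks the N–H, directed ortho-metalation then takes one of the two equivalent positions flanked by the carbamate and an OMOM group, TMSCl traps the aryllithium, and mild aqueous acid hydrolyses only the N–Si bond.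

Step 6
Reactants: 12 4-geranyl-3,5-bis(methoxymethoxy)-2-(trimethylsilyl)phenyl N-isopropylcarbamate
Product: 14 4-geranyl-3,5-bis(methoxymethoxy)-2-(trimethylsilyl)phenyl trifluoromethanesulfonate, via silyl phenol 13 (not isolated)
Conditions: DBU (1.5 equiv), Et2NH (1.2 equiv), MeCN, 40 °C; then PhNTf2 (1.5 equiv), rt
Reagents that add atoms: N-phenylbis(trifluoromethanesulfonimide), O=S(=O)(N(c1ccccc1)S(=O)(=O)C(F)(F)F)C(F)(F)F
Why: DBU induces E1cB loss of isopropyl isocyanate (caught by Et2NH as a urea), and the phenoxide is sulfonylated in situ, which is the standard end of the carbamate route to 2-silylaryl triflates.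

Step 7
Reactants: 15 1-(3-hydroxy-4-methoxyphenyl)ethanone
Product: 16 1-[4-methoxy-3-(methoxymethoxy)phenyl]ethanone
Conditions: MOMCl (1.3 equiv), iPr2NEt (1.6 equiv), CH2Cl2, 0 °C to rt
Reagents that add atoms: chloromethyl methyl ether, COCCl
Why: O-alkylation of the phenol gives the same acetal as on ring A, so one final operation frees all three hydroxyl groups and no phenol is left to add to the aryne.

Step 8
Reactants: 16 1-[4-methoxy-3-(methoxymethoxy)phenyl]ethanone
Product: 17 methyl 3-[4-methoxy-3-(methoxymethoxy)phenyl]-3-oxopropanoate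
Conditions: NaH (2.2 equiv), (MeO)2CO (4 equiv), THF, reflux; AcOH quench
Reagents that add atoms: dimethyl carbonate, COC(=O)OC
Why: Crossed Claisen condensation of the ketone enolate with the non-enolisable carbonate is driven by deprotonation of the beta-keto ester formed.

Step 9
Reactants: 17 methyl 3-[4-methoxy-3-(methoxymethoxy)phenyl]-3-oxopropanoate
Product: 18 methyl (3S)-3-hydroxy-3-[4-methoxy-3-(methoxymethoxy)phenyl]propanoate
Conditions: RuCl[(S,S)-TsDPEN](p-cymene) (1 mol %), HCO2H/Et3N (5:2), EtOAc, 30 °C
Reagents that add atoms: none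
Why: In this Noyori asymmetric transfer hydrogenation, RuH[(S,S)-TsDPEN](p-cymene) delivers hydride to the Re face of the aryl ketone, oriented by the CH–pi contact between the cymene ligand and the aryl ring, which gives the (S) carbinol that becomes C2.

Step 10
Reactants: 18 methyl (3S)-3-hydroxy-3-[4-methoxy-3-(methoxymethoxy)phenyl]propanoate
Product: 19 methyl (3S)-3-[4-methoxy-3-(methoxymethoxy)phenyl]-3-(trimethylsilyloxy)propanoate
Conditions: TMSCl (1.3 equiv), imidazole (2 equiv), CH2Cl2, 0 °C
Reagents that add atoms: chlorotrimethylsilane, C[Si](C)(C)Cl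
Why: O-silylation replaces the O–H proton by a fluoride-labile group without touching the stereocenter.

Step 11
Reactants: 19 methyl (3S)-3-[4-methoxy-3-(methoxymethoxy)phenyl]-3-(trimethylsilyloxy)propanoate; 14 4-geranyl-3,5-bis(methoxymethoxy)-2-(trimethylsilyl)phenyl trifluoromethanesulfonate
Product: 23 (2S)-6-geranyl-5,7-bis(methoxymethoxy)-2-[4-methoxy-3-(methoxymethoxy)phenyl]chroman-4-one, via alkoxide 20 (not isolated), via aryne 21 (not isolated), via aryl anion 22 (not isolated)
Conditions: 19 (1.0 equiv), 14 (1.3 equiv), [Bu4N][Ph3SiF2] (1.3 equiv, slow addition), 4 Å MS, THF (0.03 M), 0 °C to rt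
Reagents that add atoms: none
Why: Proposed new method: fluoride, and then the methoxide expelled by the ring closure, strips both silyl groups so that alkoxide 20 and aryne 21 meet in a proton-free medium, O1 adds to C8a, carbanion 22 appears at C4a and attacks the ester carbon C4 with loss of methoxide, which forms O1–C8a and C4–C4a in one operation. The closest known reaction types are the fluoride-induced annulation of arynes with salicylate esters to xanthones and the O–H insertion of aliphatic alcohols into arynes, and the new element is an aliphatic beta-silyloxy ester as the two-point partner, giving a chroman-4-one. Ring C closes by a 6-exo-trig acyl substitution of the aryl anion on the ester carbonyl. No stereocenter is created, since C2 comes in from 19 and neither its C2–O1 nor its C2–C3 bond is touched, so the (S) configuration is retained. The step needs regioselective addition to the aryne, secured by the C5 OMOM group, whose inductive pull makes C8a the electrophilic terminus and stabilises charge at C4a (C8a also has only C8–H as neighbour), and it needs acyl capture to outrun protonation, secured by the silyl ether in place of O–H and by THF in place of an acidic solvent. The fluoride is limited so that, together with the released methoxide, it just matches the silicon present, which leaves no free base to open ring C by E1cB and racemise C2.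

Step 12
Reactants: 23 (2S)-6-geranyl-5,7-bis(methoxymethoxy)-2-[4-methoxy-3-(methoxymethoxy)phenyl]chroman-4-one
Product: 24 (2S)-6-geranyl-5,7-dihydroxy-2-(3-hydroxy-4-methoxyphenyl)chroman-4-one
Conditions: HCl (1 M in MeOH), 40 °C
Reagents that add atoms: none
Why: Acid-catalysed acetal exchange with methanol removes all three MOM groups as dimethoxymethane under dilute conditions, which have precedent on prenylated and geranylated flavanones and should be too weak to protonate the trisubstituted alkenes or ionise the C2–O1 bond.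

Compound list
1 | resorcinol | Oc1cccc(O)c1 | starting material
2 | 1,3-bis(methoxymethoxy)benzene | COCOc1cccc(OCOC)c1 | intermediate
3 | geranyl bromide | BrC/C=C(\C)CCC=C(C)C | starting material
4 | 2,6-bis(methoxymethoxy)phenyllithium (not isolated) | [Li]c1c(OCOC)cccc1OCOC | intermediate
5 | 2-geranyl-1,3-bis(methoxymethoxy)benzene | COCOc1cccc(OCOC)c1C/C=C(\C)CCC=C(C)C | intermediate
6 | 4-geranyl-3,5-bis(methoxymethoxy)phenylboronic acid pinacol ester (not isolated) | COCOc1cc(B2OC(C)(C)C(C)(C)O2)cc(OCOC)c1C/C=C(\C)CCC=C(C)C | intermediate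
7 | 4-geranyl-3,5-bis(methoxymethoxy)phenol | COCOc1cc(O)cc(OCOC)c1C/C=C(\C)CCC=C(C)C | intermediate
8 | 4-geranyl-3,5-bis(methoxymethoxy)phenyl N-isopropylcarbamate | COCOc1cc(OC(=O)NC(C)C)cc(OCOC)c1C/C=C(\C)CCC=C(C)C | intermediate
9 | N-(tert-butyldimethylsilyl) derivative of 8 (not isolated) | COCOc1cc(OC(=O)N(C(C)C)[Si](C)(C)C(C)(C)C)cc(OCOC)c1C/C=C(\C)CCC=C(C)C | intermediate
10 | 2-lithio derivative of 9 (not isolated) | COCOc1cc(OC(=O)N(C(C)C)[Si](C)(C)C(C)(C)C)c([Li])c(OCOC)c1C/C=C(\C)CCC=C(C)C | intermediate
11 | 2-trimethylsilyl derivative of 9 (not isolated) | COCOc1cc(OC(=O)N(C(C)C)[Si](C)(C)C(C)(C)C)c([Si](C)(C)C)c(OCOC)c1C/C=C(\C)CCC=C(C)C | intermediate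
12 | 4-geranyl-3,5-bis(methoxymethoxy)-2-(trimethylsilyl)phenyl N-isopropylcarbamate | COCOc1cc(OC(=O)NC(C)C)c([Si](C)(C)C)c(OCOC)c1C/C=C(\C)CCC=C(C)C | intermediate
13 | 4-geranyl-3,5-bis(methoxymethoxy)-2-(trimethylsilyl)phenol (not isolated) | COCOc1cc(O)c([Si](C)(C)C)c(OCOC)c1C/C=C(\C)CCC=C(C)C | intermediate
14 | 4-geranyl-3,5-bis(methoxymethoxy)-2-(trimethylsilyl)phenyl trifluoromethanesulfonate | COCOc1cc(OS(=O)(=O)C(F)(F)F)c([Si](C)(C)C)c(OCOC)c1C/C=C(\C)CCC=C(C)C | intermediate
15 | 1-(3-hydroxy-4-methoxyphenyl)ethanone | COc1ccc(C(C)=O)cc1O | starting material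
16 | 1-[4-methoxy-3-(methoxymethoxy)phenyl]ethanone | COCOc1cc(C(C)=O)ccc1OC | intermediate
17 | methyl 3-[4-methoxy-3-(methoxymethoxy)phenyl]-3-oxopropanoate | COCOc1cc(C(=O)CC(=O)OC)ccc1OC | intermediate
18 | methyl (3S)-3-hydroxy-3-[4-methoxy-3-(methoxymethoxy)phenyl]propanoate | COc1ccc([C@H](CC(=O)OC)O)cc1OCOC | intermediate
19 | methyl (3S)-3-[4-methoxy-3-(methoxymethoxy)phenyl]-3-(trimethylsilyloxy)propanoate | COc1ccc([C@H](CC(=O)OC)O[Si](C)(C)C)cc1OCOC | intermediate
20 | tetrabutylammonium alkoxide of 18 (not isolated) | COc1ccc([C@H](CC(=O)OC)[O-])cc1OCOC.CCCC[N+](CCCC)(CCCC)CCCC | intermediate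
21 | 4-geranyl-3,5-bis(methoxymethoxy)benzyne (not isolated) | C1#CC(OCOC)=C(C/C=C(\C)CCC=C(C)C)C(OCOC)=C1 | intermediate
22 | C4a aryl anion formed by addition of 20 to C8a of 21 (not isolated) | COc1ccc([C@H](CC(=O)OC)Oc2cc(OCOC)c(C/C=C(\C)CCC=C(C)C)c(OCOC)[c-]2)cc1OCOC.CCCC[N+](CCCC)(CCCC)CCCC | intermediate
23 | (2S)-6-geranyl-5,7-bis(methoxymethoxy)-2-[4-methoxy-3-(methoxymethoxy)phenyl]chroman-4-one | COc1ccc([C@@H]2CC(=O)c3c(cc(OCOC)c(C/C=C(\C)CCC=C(C)C)c3OCOC)O2)cc1OCOC | intermediate
24 | (2S)-6-geranyl-5,7-dihydroxy-2-(3-hydroxy-4-methoxyphenyl)chroman-4-one | COc1ccc([C@@H]2CC(=O)c3c(cc(O)c(C/C=C(\C)CCC=C(C)C)c3O)O2)cc1O | target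

Total step count: 12. Longest linear sequence: 8 (steps 1 to 6, 11, 12).

Steps most likely to fail

1. Step 11 (bears the label).
- What may go wrong: the aryl anion is protonated before acyl capture. The free alkoxide undergoes retro-aldol cleavage or beta-elimination. Ring C opens under base, with erosion of the configuration at C2.
- Fallback: it uses known chemistry, sets out from 18 and 14, and returns at 23.
- First stage: O–H insertion of the free alcohol into aryne 21 (KF, 18-crown-6, THF, −20 °C, attack again at C8a) should give methyl (3S)-3-[4-geranyl-3,5-bis(methoxymethoxy)phenoxy]-3-[4-methoxy-3-(methoxymethoxy)phenyl]propanoate F1.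
- Second stage: Me3SnOH in 1,2-dichloroethane cleaves the methyl ester without strong base to give (3S)-3-[4-geranyl-3,5-bis(methoxymethoxy)phenoxy]-3-[4-methoxy-3-(methoxymethoxy)phenyl]propanoic acid F2.
- Third stage: mixed-anhydride activation with (CF3CO)2O in CH2Cl2 at −20 to 0 °C closes ring C by intramolecular Friedel–Crafts acylation. The two positions ortho to O1 are equivalent, so only 23 can form.

2. Step 3.
- What may go wrong: hydroboration or isomerisation of the geranyl alkenes by the iridium boryl species and HBpin competes with arene borylation.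
- Fallback: it reverses the order of events, sets out from 2, and returns at 7.
- Borylation of 2 under the same catalyst system goes to its only unhindered C–H and gives 3,5-bis(methoxymethoxy)phenylboronic acid pinacol ester F3.
- Basic peroxide converts this to 3,5-bis(methoxymethoxy)phenol F4.
- TIPSCl and imidazole give the non-directing, bulky [3,5-bis(methoxymethoxy)phenoxy]triisopropylsilane F5.
- n-BuLi metalates between the two OMOM groups to give 2,6-bis(methoxymethoxy)-4-(triisopropylsilyloxy)phenyllithium F6.
- Bromide 3 alkylates this to [4-geranyl-3,5-bis(methoxymethoxy)phenoxy]triisopropylsilane F7, and Bu4NF then frees phenol 7.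

3. Step 12.
- What may go wrong: acid induces cyclisation of the proximal geranyl double bond onto a freed C5 or C7 hydroxyl group, and partial racemisation occurs through ionisation of the C2–O1 bond, assisted by the para methoxy group.
- Fallback: it avoids Brønsted acid by changing the protecting groups first, sets out from 23, and returns at 24.
- TMSOTf and 2,2'-bipyridyl in CH2Cl2 at 0 °C transfer each methoxymethyl group to the bipyridyl nitrogen and should leave (2S)-6-geranyl-2-[4-methoxy-3-(trimethylsilyloxy)phenyl]-5,7-bis(trimethylsilyloxy)chroman-4-one F8.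
- Water in THF at neutral pH hydrolyses F8 to 24.

Further compounds
F1 | step 11 | methyl (3S)-3-[4-geranyl-3,5-bis(methoxymethoxy)phenoxy]-3-[4-methoxy-3-(methoxymethoxy)phenyl]propanoate | COc1ccc([C@H](CC(=O)OC)Oc2cc(OCOC)c(C/C=C(\C)CCC=C(C)C)c(OCOC)c2)cc1OCOC
F2 | step 11 | (3S)-3-[4-geranyl-3,5-bis(methoxymethoxy)phenoxy]-3-[4-methoxy-3-(methoxymethoxy)phenyl]propanoic acid | COc1ccc([C@H](CC(=O)O)Oc2cc(OCOC)c(C/C=C(\C)CCC=C(C)C)c(OCOC)c2)cc1OCOC
F3 | step 3 | 3,5-bis(methoxymethoxy)phenylboronic acid pinacol ester | COCOc1cc(B2OC(C)(C)C(C)(C)O2)cc(OCOC)c1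
F4 | step 3 | 3,5-bis(methoxymethoxy)phenol | COCOc1cc(O)cc(OCOC)c1
F5 | step 3 | [3,5-bis(methoxymethoxy)phenoxy]triisopropylsilane | COCOc1cc(O[Si](C(C)C)(C(C)C)C(C)C)cc(OCOC)c1
F6 | step 3 | 2,6-bis(methoxymethoxy)-4-(triisopropylsilyloxy)phenyllithium | [Li]c1c(OCOC)cc(O[Si](C(C)C)(C(C)C)C(C)C)cc1OCOC
F7 | step 3 | [4-geranyl-3,5-bis(methoxymethoxy)phenoxy]triisopropylsilane | COCOc1cc(O[Si](C(C)C)(C(C)C)C(C)C)cc(OCOC)c1C/C=C(\C)CCC=C(C)C
F8 | step 12 | (2S)-6-geranyl-2-[4-methoxy-3-(trimethylsilyloxy)phenyl]-5,7-bis(trimethylsilyloxy)chroman-4-one | COc1ccc([C@@H]2CC(=O)c3c(cc(O[Si](C)(C)C)c(C/C=C(\C)CCC=C(C)C)c3O[Si](C)(C)C)O2)cc1O[Si](C)(C)C
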